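**Assumption:** the target is (2S)-7,4'-dihydroxy-8,3',5'-triprenylflavanone (the SMILES stereocentre works out as S), and the chiral Rh ligand is bought, not made.

## Retrosynthetic overview

1. Global desilylation of a bis-silyl (2S)-flavanone gives the target; fluoride is buffered to avoid retro-oxa-Michael racemisation and acid-induced prenyl cyclisation.
2. The C2–aryl bond and the only stereocentre come from a Rh-catalysed asymmetric 1,4-addition of a B-ring arylboronic acid to a preformed A/C-ring chromone.
3. The chromone (pyranone ring, the only ring formed) comes from 2,4-dihydroxyacetophenone: C3-prenylation, 4-O-silylation, then enaminone formation and cyclisation.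
4. The boronic acid comes from 4-bromophenol: double ortho-C-prenylation, O-silylation, then Li–Br exchange and borylation.

## Route

**Step 1**
Reactants: **1** 2,4-dihydroxyacetophenone; **2** prenyl bromide (1-bromo-3-methylbut-2-ene)
Product: **3** 1-[2,4-dihydroxy-3-(3-methylbut-2-en-1-yl)phenyl]ethanone
Conditions: 10% aq. KOH, **2** (1.0 equiv), 0 °C → rt; chromatography to remove the 5-prenyl and O-prenyl isomers (expect about 25–35%)
Reagents that add atoms: prenyl bromide, CC(C)=CCBr
Why: nuclear C-prenylation of the ambident resorcinolate in water, where C3 (ortho to both oxygens) is the most nucleophilic carbon and water disfavours O-alkylation.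

**Step 2**
Reactants: **3**; **4** triisopropylsilyl chloride (TIPSCl)
Product: **5** 1-[2-hydroxy-3-prenyl-4-(triisopropylsilyloxy)phenyl]ethanone
Conditions: TIPSCl (1.1 equiv), imidazole, DMF, rt
Reagents that add atoms: TIPSCl, CC(C)[Si](Cl)(C(C)C)C(C)C
Why: chemoselective O-silylation of the free 4-OH, since the 2-OH is deactivated by its hydrogen bond to the ketone; TIPS is chosen because this para-acyl aryl silyl ether must survive steps 3 and 7.

**Step 3**
Reactants: **5**; **6** N,N-dimethylformamide dimethyl acetal (DMF-DMA)
Product: **7** 8-prenyl-7-(triisopropylsilyloxy)-4H-chromen-4-one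
Conditions: DMF-DMA (3 equiv), toluene, 90 °C; then conc. HCl (cat.), CH2Cl2, rt, short contact
Reagents that add atoms: DMF-DMA, COC(OC)N(C)C (supplies C2 of the chromone)
Why: enaminone formation at the methyl ketone followed by acid-promoted intramolecular addition–elimination (loss of Me2NH) closes the pyranone ring faster than the phenol can add to the prenyl group.

**Step 4**
Reactants: **8** 4-bromophenol; **2** prenyl bromide (2.4 equiv)
Product: **9** 4-bromo-2,6-bis(3-methylbut-2-en-1-yl)phenol
Conditions: NaH (2.4 equiv) and **2** (2.4 equiv) in two charges, toluene, 0 °C → rt (expect about 30–40%)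
Reagents that add atoms: prenyl bromide, CC(C)=CCBr (two equivalents incorporated)
Why: ortho-selective C-alkylation of an aggregated sodium phenoxide in a non-polar solvent; the para position is blocked by Br, so both prenyl groups go ortho.

**Step 5**
Reactants: **9**; **10** tert-butyldimethylsilyl chloride (TBSCl)
Product: **11** (4-bromo-2,6-diprenylphenoxy)(tert-butyl)dimethylsilane
Conditions: TBSCl, imidazole, DMF, 40 °C
Reagents that add atoms: TBSCl, CC(C)(C)[Si](C)(C)Cl
Why: standard phenol silylation that removes the acidic OH before lithiation; the flanking prenyl groups make this ether robust.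

**Step 6**
Reactants: **11**; **12** triisopropyl borate
Product: **13** [4-(tert-butyldimethylsilyloxy)-3,5-diprenylphenyl]boronic acid
Conditions: n-BuLi (1.1 equiv), THF, −78 °C; B(OiPr)3, −78 °C → rt; aq. NH4Cl
Reagents that add atoms: triisopropyl borate, CC(C)OB(OC(C)C)OC(C)C; water, O (hydrolysis to B(OH)2)
Why: Li–Br exchange at −78 °C outpaces deprotonation of the prenyl CH2, and the aryllithium is para to OSi so no retro-Brook shift occurs; borate trapping and hydrolysis give the boronic acid.

**Step 7**
Reactants: **7**; **13** (2.5 equiv)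
Product: **14** (2S)-2-[4-(tert-butyldimethylsilyloxy)-3,5-diprenylphenyl]-8-prenyl-7-(triisopropylsilyloxy)chroman-4-one
Conditions: [RhCl(C2H4)2]2 (1.5 mol %), (S)-MeO-F12-BIPHEP (3.3 mol %), aq. KOH (10 mol %), CH2Cl2/H2O 10:1, 35 °C
Reagents that add atoms: none (only **7** and **13**)
Why: Hayashi–Miyaura Rh-catalysed asymmetric 1,4-addition, in which the electron-poor biaryl bisphosphine delivers the aryl group to one face of chromone C2 to set the 2S centre.
Ligand sense: (S) is predicted by analogy with (S)-BINAP giving (S)-3-arylcyclohexanone, which maps onto 2S here. Confirm on the first run by chiral HPLC and CD, and use the (R)-ligand if the sense is opposite.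

**Step 8**
Reactants: **14**
Product: **15** sophoranone, (2S)-7-hydroxy-2-(4-hydroxy-3,5-diprenylphenyl)-8-prenylchroman-4-one
Conditions: TBAF/AcOH (1:1, 3 equiv), THF, 0 °C → rt
Reagents that add atoms: none
Why: fluoride cleaves both aryl silyl ethers, and the AcOH buffer prevents phenoxide-driven retro-oxa-Michael ring opening (racemisation at C2) while avoiding the strong acid that would cyclise ortho-prenylphenols to chromans.

## Compound list

1 | 2,4-dihydroxyacetophenone | CC(=O)c1ccc(O)cc1O | starting material
2 | prenyl bromide | CC(C)=CCBr | starting material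
3 | 2,4-dihydroxy-3-prenylacetophenone | CC(=O)c1ccc(O)c(CC=C(C)C)c1O | intermediate
4 | triisopropylsilyl chloride | CC(C)[Si](Cl)(C(C)C)C(C)C | starting material (reagent)
5 | 2-hydroxy-3-prenyl-4-(TIPS-oxy)acetophenone | CC(=O)c1ccc(O[Si](C(C)C)(C(C)C)C(C)C)c(CC=C(C)C)c1O | intermediate
6 | DMF dimethyl acetal | COC(OC)N(C)C | starting material (reagent)
7 | 8-prenyl-7-(TIPS-oxy)chromen-4-one | CC(C)=CCc1c(O[Si](C(C)C)(C(C)C)C(C)C)ccc2c(=O)ccoc12 | intermediate
8 | 4-bromophenol | Oc1ccc(Br)cc1 | starting material
9 | 4-bromo-2,6-diprenylphenol | CC(C)=CCc1cc(Br)cc(CC=C(C)C)c1O | intermediate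
10 | tert-butyldimethylsilyl chloride | CC(C)(C)[Si](C)(C)Cl | starting material (reagent)
11 | 4-bromo-2,6-diprenylphenyl TBS ether | CC(C)=CCc1cc(Br)cc(CC=C(C)C)c1O[Si](C)(C)C(C)(C)C | intermediate
12 | triisopropyl borate | CC(C)OB(OC(C)C)OC(C)C | starting material (reagent)
13 | [4-(TBS-oxy)-3,5-diprenylphenyl]boronic acid | CC(C)=CCc1cc(B(O)O)cc(CC=C(C)C)c1O[Si](C)(C)C(C)(C)C | intermediate
14 | (2S)-7-O-TIPS-4'-O-TBS-sophoranone | CC(C)=CCc1cc([C@@H]2CC(=O)c3ccc(O[Si](C(C)C)(C(C)C)C(C)C)c(CC=C(C)C)c3O2)cc(CC=C(C)C)c1O[Si](C)(C)C(C)(C)C | intermediate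
15 | sophoranone | CC(C)=CCc1cc([C@@H]2CC(=O)c3ccc(O)c(CC=C(C)C)c3O2)cc(CC=C(C)C)c1O | target

## Summary

Total steps: 8.
Longest linear sequence: 5 (steps 1 → 2 → 3 → 7 → 8, or 4 → 5 → 6 → 7 → 8).

Steps most likely to fail:

1. **Step 7** (asymmetric 1,4-addition). The 7-siloxychromone is a weak acceptor, the aryl group can add 1,2 to the product ketone, and the ee and facial sense are unverified for this substrate.
   Fallback: abandon the chromone and use an organocatalytic oxa-Michael closure. Convert **5** to its tert-butyl β-ketoester and condense it (Knoevenagel) with 4-(TBS-oxy)-3,5-diprenylbenzaldehyde. Cyclise with a cinchona-thiourea catalyst, then decarboxylate to the (2S)-flavanone.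

2. **Step 1** (C3-prenylation of resacetophenone). Yield is low and the 5-prenyl and O-prenyl isomers must be separated.
   Fallback: install the prenyl group by aromatic Claisen rearrangement. Alkylate commercial 7-hydroxychromone with 3-chloro-3-methylbut-1-yne, reduce with Lindlar catalyst to the 1,1-dimethylallyl ether, and heat for the [3,3] shift to C8. Silylate to reach **7**.

3. **Step 4** (double ortho-C-prenylation of 4-bromophenol). Mono-alkylation, O-alkylation and dienone by-products compete.
   Fallback: switch from phenoxide alkylation to aryl-metal chemistry. Iodinate **8** to 4-bromo-2,6-diiodophenol and protect the OH. Carry out two iodine-selective I/Mg exchanges (iPrMgCl·LiCl), each followed by Cu-catalysed coupling with prenyl bromide; the C–Br bond is kept for the borylation.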